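The earlier runs and the new flask were generated by integration for substances that don't exist, and the scatter is random.

The rate constants are not given, but one ratio of them can be read from the two earlier runs.

| flask | starting material | remark | time |
|---|---|---|---|
| blue | 0.050 M | run made earlier |  |
| ochre | 0.20 M | run made earlier |  |
| flask | 0.10 M |  | 2.5 h |

- blue (time / h: target / %, intermediate C / %, starting material / %): 0.250: 25.3, 32.3, 0.1; 0.333: 30.3, 37.0, 0; 0.500: 32.6, 39.2, 0; 0.833: 35.0, 39.1, 0.3; 1.33: 34.8, 39.9, 0; 2.00: 34.0, 40.4, 0; 3.00: 34.2, 42.0, 0
- ochre (time / h: target / %, intermediate C / %, starting material / %): 0.417: 20.3, 22.5, 0; 0.833: 21.9, 24.5, 0; 1.33: 18.8, 25.0, 2.1; 1.50: 20.6, 24.9, 0.4; 2.00: 19.0, 25.7, 0.3; 2.50: 20.3, 23.4, 0.2; 3.00: 19.6, 25.3, 0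

(scatter of a reading: 1 percentage point)

* at 2.5 h, what has stopped the reaction, if anything has (all of the starting material has reacted / forward and back rates have come level / it is still moving)
* amount of target at 2.5 h, in percent of the starting material charged
* amount of intermediate C at 2.5 h, in percent of the starting material charged

- the reaction counts as stopped when no species that holds the starting material changes by six tenths of a point or more over the second half of the time

Starting material already reads 0% at 0.333 h in the blue run and 0% at 0.417 h in the ochre run, so watch the early readings. But target plus intermediate C reads 76.2% at the last blue reading and 44.9% at the last ochre reading, so this pair reads lower in the ochre run, which has the larger charge.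

So follow one molecule of starting material: I take it that at each moment it enters a first-order road to this pair or a second-order loss. I write c for its starting concentration and g for the second-order rate over the first-order rate, per unit of concentration. The chance of the first-order road over a whole run, the selectivity s, is then ln(1+gc)/(gc).

The ochre pair asks for gc near 3, which gives the loss strength g = 15.0 M⁻¹, with s = 46.2% for the ochre run. The test is blue, where s = 74.6% stands against the 76.2% read.

For this flask, s = 61.1%. Target reads 44.9% of the pair at the last blue reading, so with that split I expect 27.4% target and 33.7% intermediate C.

The forecast, resting on “a second-order loss competing with first-order product formation”, says all of the starting material has reacted, with target 27% (25% to 29%) and intermediate C 32.5% (30% to 35%).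

The flask gives this at 2.5 h: all of the starting material has reacted, with 0% left, target 27.6% and intermediate C 32.9%.

    intermediate B → intermediate C (k = 0.0280 s⁻¹)
    starting material → intermediate A (k = 0.0480 s⁻¹)
    2 starting material → homo dimer (k = 0.370 M⁻¹ s⁻¹)
    intermediate C ⇌ target (K = 0.840, k = 0.0350 s⁻¹)
    intermediate A → intermediate B (k = 0.00190 s⁻¹)

In this flask, the 38.9% that my s leaves over stands beside homo dimer at 39.5% at 2.50 h, each homo dimer counted as two. With the same g, I reckon s = 71.3% for the neighbour flask at 0.060 M, which holds target 32.3%, intermediate C 38.5% and homo dimer 29.2% at 2.50 h.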